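Assumption: the target has no stereocentre (it is achiral), so there is no enantiomer to select; transient stereocentres are carried as racemates and are destroyed before the end.

**Retrosynthetic overview**
- Target ⇐ acid-mediated dehydration and MOM removal of a 3-hydroxyisoflavanone; the C2=C3 double bond comes from the C3 carbinol.
- Key C3–C4 bond: carbene-catalysed intramolecular crossed benzoin. The A-ring aldehyde carbon becomes an acyl anion equivalent and attacks the B-ring aryl ketone carbon (both normally electrophilic), closing ring C.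
- O1–C2 bond: Williamson ether link between an A-ring salicylaldehyde and a B-ring α-chloro ketone, made in the same flask as the benzoin step.
- B-ring α-chloro ketone ⇐ 6-bromo-2,2-dimethylchromene (Br/Li exchange, chloroacetyl Weinreb amide) ⇐ 5-bromo-2,4-dihydroxybenzaldehyde plus an isobutenyl Grignard reagent; the aldehyde position fixes the linear ring fusion.
- Ring order: benzene rings A and B are bought; the dimethylpyran ring is made first; pyranone ring C is made last.

**Route**

Step 1
Reactants: 1 2,4,6-trihydroxybenzaldehyde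
Product: 2 2-hydroxy-4,6-bis(methoxymethoxy)benzaldehyde
Conditions: MOMCl (2.1 equiv), K2CO3 (2.5 equiv), acetone, 0 °C to rt
Reagents that add atoms: chloromethyl methyl ether (MOMCl), COCCl
Why: Williamson-type O-alkylation (MOM protection) takes the two non-chelated phenols, while the OH hydrogen-bonded to the aldehyde stays free and is the one needed later for the ether link.

Step 2
Reactants: 3 5-bromo-2,4-dihydroxybenzaldehyde
Product: 4 5-bromo-2-hydroxy-4-(methoxymethoxy)benzaldehyde
Conditions: MOMCl (1.05 equiv), K2CO3 (1.2 equiv), acetone, 0 °C to rt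
Reagents that add atoms: chloromethyl methyl ether (MOMCl), COCCl
Why: Selective Williamson-type MOM protection of the more acidic, non-chelated 4-OH leaves the chelated 2-OH free to become the pyran oxygen.

Step 3
Reactants: 4 5-bromo-2-hydroxy-4-(methoxymethoxy)benzaldehyde; 5 (2-methylprop-1-en-1-yl)magnesium bromide
Product: 8 6-bromo-7-(methoxymethoxy)-2,2-dimethyl-2H-chromene, via allylic alcohol 6 (not isolated), via o-quinone methide 7 (not isolated)
Conditions: 5 (2.5 equiv), THF, 0 °C to rt; aq NH4Cl; then PPTS (5 mol%), toluene, 60 °C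
Reagents that add atoms: none
Why: Grignard 1,2-addition (the first equivalent only deprotonates the phenol) gives the doubly activated o-hydroxybenzylic allylic alcohol, which loses water to the vinyl o-quinone methide and closes by oxa-6π electrocyclisation; the ring position is dictated by the aldehyde, so no angular isomer can form, and the racemic carbinol centre is destroyed.

Step 4
Reactants: 8 6-bromo-7-(methoxymethoxy)-2,2-dimethyl-2H-chromene; 9 2-chloro-N-methoxy-N-methylacetamide
Product: 11 2-chloro-1-[7-(methoxymethoxy)-2,2-dimethyl-2H-chromen-6-yl]ethan-1-one, via aryllithium 10 (not isolated)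
Conditions: n-BuLi (1.05 equiv), THF, −78 °C; then 9 (1.2 equiv), −78 °C; AcOH quench at −78 °C
Reagents that add atoms: none
Why: Bromine–lithium exchange followed by Weinreb amide acylation, where the chelated tetrahedral adduct prevents over-addition and keeps the α-chloride intact until the quench.

Step 5
Reactants: 2 2-hydroxy-4,6-bis(methoxymethoxy)benzaldehyde (1.05 equiv); 11 2-chloro-1-[7-(methoxymethoxy)-2,2-dimethyl-2H-chromen-6-yl]ethan-1-one
Product: 13 3-hydroxy-5,7-bis(methoxymethoxy)-3-[7-(methoxymethoxy)-2,2-dimethyl-2H-chromen-6-yl]-2,3-dihydro-4H-chromen-4-one (racemic), via keto-aldehyde ether 12 (not isolated)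
Conditions: K2CO3 (2.0 equiv), NaI (10 mol%), MeCN, rt; then 2-(pentafluorophenyl)-6,7-dihydro-5H-pyrrolo[2,1-c][1,2,4]triazol-2-ium tetrafluoroborate (15 mol%), 40 °C
Reagents that add atoms: none
Why: Williamson etherification gives 12, and the carbene freed by the carbonate then adds to the aldehyde to form a catalyst-bound Breslow-type acyl anion equivalent whose carbon attacks the tethered aryl ketone in a six-membered intramolecular crossed benzoin reaction; the C3 carbinol centre forms as a racemate and is erased in step 6.

Step 6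
Reactants: 13 3-hydroxy-5,7-bis(methoxymethoxy)-3-[7-(methoxymethoxy)-2,2-dimethyl-2H-chromen-6-yl]-2,3-dihydro-4H-chromen-4-one (racemic)
Product: 14 5,7-dihydroxy-3-(7-hydroxy-2,2-dimethyl-2H-chromen-6-yl)-4H-chromen-4-one (eriosemaone D)
Conditions: HCl (2 M), MeOH–THF 3:1, 50 °C
Reagents that add atoms: none
Why: Acid-catalysed acetal exchange removes the three MOM groups, and the tertiary 3-hydroxyl, benzylic to an ortho-hydroxy, para-alkoxy aryl ring, ionises to an o-quinone-methide-type cation and loses the C2 proton in an E1 dehydration to the conjugated chromone, erasing the only stereocentre of the route.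

**Compound list**
1 | 2,4,6-trihydroxybenzaldehyde | O=Cc1c(O)cc(O)cc1O | starting material
2 | 2-hydroxy-4,6-bis(methoxymethoxy)benzaldehyde | O=Cc1c(O)cc(OCOC)cc1OCOC | intermediate
3 | 5-bromo-2,4-dihydroxybenzaldehyde | O=Cc1cc(Br)c(O)cc1O | starting material
4 | 5-bromo-2-hydroxy-4-(methoxymethoxy)benzaldehyde | O=Cc1cc(Br)c(OCOC)cc1O | intermediate
5 | (2-methylprop-1-en-1-yl)magnesium bromide | CC(C)=C[Mg]Br | starting material
6 | 4-bromo-2-(1-hydroxy-3-methylbut-2-en-1-yl)-5-(methoxymethoxy)phenol (racemic; not isolated) | CC(C)=CC(O)c1cc(Br)c(OCOC)cc1O | intermediate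
7 | 4-bromo-3-(methoxymethoxy)-6-(3-methylbut-2-en-1-ylidene)cyclohexa-2,4-dien-1-one (o-quinone methide; exocyclic geometry undefined; not isolated) | O=C1C=C(OCOC)C(Br)=CC1=CC=C(C)C | intermediate
8 | 6-bromo-7-(methoxymethoxy)-2,2-dimethyl-2H-chromene | CC1(C)C=Cc2cc(Br)c(OCOC)cc2O1 | intermediate
9 | 2-chloro-N-methoxy-N-methylacetamide | CON(C)C(=O)CCl | starting material
10 | [7-(methoxymethoxy)-2,2-dimethyl-2H-chromen-6-yl]lithium (not isolated) | CC1(C)C=Cc2cc([Li])c(OCOC)cc2O1 | intermediate
11 | 2-chloro-1-[7-(methoxymethoxy)-2,2-dimethyl-2H-chromen-6-yl]ethan-1-one | CC1(C)C=Cc2cc(C(=O)CCl)c(OCOC)cc2O1 | intermediate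
12 | 2-{2-[7-(methoxymethoxy)-2,2-dimethyl-2H-chromen-6-yl]-2-oxoethoxy}-4,6-bis(methoxymethoxy)benzaldehyde (not isolated) | O=Cc1c(OCC(=O)c2cc3C=CC(C)(C)Oc3cc2OCOC)cc(OCOC)cc1OCOC | intermediate
13 | 3-hydroxy-5,7-bis(methoxymethoxy)-3-[7-(methoxymethoxy)-2,2-dimethyl-2H-chromen-6-yl]-2,3-dihydro-4H-chromen-4-one (racemic at C3) | O=C1c2c(OCOC)cc(OCOC)cc2OCC1(O)c1cc2C=CC(C)(C)Oc2cc1OCOC | intermediate
14 | 5,7-dihydroxy-3-(7-hydroxy-2,2-dimethyl-2H-chromen-6-yl)-4H-chromen-4-one (eriosemaone D; achiral) | CC1(C)C=Cc2cc(-c3coc4cc(O)cc(O)c4c3=O)c(O)cc2O1 | target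

**Step count and risks**
Total step count: 6. Longest linear sequence: 5 (steps 2, 3, 4, 5, 6).

Steps most likely to fail:

Step 5 (tandem etherification and carbene benzoin). The aldehyde is di-ortho-oxygenated and electron-rich, so the acyl anion equivalent forms slowly. Base-induced aldol closure of 12 to a 2-aroylbenzofuran can compete, and unreacted 11 can alkylate the carbene. The fallback sets out from keto-aldehyde ether 12, isolated after the etherification (K2CO3, acetone, rt, no carbene added). It is cyclised by ketyl umpolung with SmI2 (divalent samarium) in THF/t-BuOH at −78 °C, an intramolecular pinacol coupling that gives 5,7-bis(methoxymethoxy)-3-[7-(methoxymethoxy)-2,2-dimethyl-2H-chromen-6-yl]-3,4-dihydro-2H-chromene-3,4-diol F1 as a mixture of racemic diastereomers. Parikh–Doering oxidation (SO3·pyridine, DMSO, Et3N, 0 °C) of the secondary benzylic alcohol then returns to the route at 13.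

Step 6 (one-flask dehydration and triple MOM removal). The dimethylchromene double bond may add methanol or dimerise in warm acid, and the α-keto tertiary alcohol may ionise sluggishly. The fallback sets out from 13 and separates the two events. Syn-elimination with the Burgess reagent (methyl N-(triethylammoniosulfonyl)carbamate, THF, 50 °C) gives 5,7-bis(methoxymethoxy)-3-[7-(methoxymethoxy)-2,2-dimethyl-2H-chromen-6-yl]-4H-chromen-4-one F2. The MOM groups are then removed without protic acid by ZnBr2 and propane-1-thiol in CH2Cl2 at rt, which comes back to the route at 14.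

Step 3 (Grignard addition and cyclodehydration). The phenoxide-deactivated aldehyde may add slowly, the o-quinone methide may dimerise, and the aryl MOM ether may suffer during the acid-triggered closure. The fallback sets out from 4 and uses a boron-mediated Petasis-type condensation with 2-methylprop-1-enylboronic acid and dibenzylamine (20 mol%) in dioxane at 90 °C. This forms 4-bromo-2-[1-(dibenzylamino)-3-methylbut-2-en-1-yl]-5-(methoxymethoxy)phenol F3, which expels dibenzylamine thermally and rejoins the route at o-quinone methide 7, which closes to 8.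

**Further compounds**
F1 | step 5 | 5,7-bis(methoxymethoxy)-3-[7-(methoxymethoxy)-2,2-dimethyl-2H-chromen-6-yl]-3,4-dihydro-2H-chromene-3,4-diol (racemic diastereomer mixture) | OC1c2c(OCOC)cc(OCOC)cc2OCC1(O)c1cc2C=CC(C)(C)Oc2cc1OCOC
F2 | step 6 | 5,7-bis(methoxymethoxy)-3-[7-(methoxymethoxy)-2,2-dimethyl-2H-chromen-6-yl]-4H-chromen-4-one | O=c1c(-c2cc3C=CC(C)(C)Oc3cc2OCOC)coc2cc(OCOC)cc(OCOC)c12
F3 | step 3 | 4-bromo-2-[1-(dibenzylamino)-3-methylbut-2-en-1-yl]-5-(methoxymethoxy)phenol (racemic) | CC(C)=CC(N(Cc1ccccc1)Cc1ccccc1)c1cc(Br)c(OCOC)cc1O
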